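**Retrosynthetic overview**
1. Last ring: the nine-membered β-keto lactone is closed at the acyl C–O bond between the ring-A carboxyl carbon and the tertiary carbinol oxygen, by capture of an acylketene, after the two fragments are joined.
2. Fragment union: the C–C bond between lactone C-3 and the ring-A carbon β to the ketone is made by Michael addition of the γ-lactone enolate to a cyclohexenone ester; ring A itself comes from cyclohex-2-en-1-one.
3. First ring formed (key step): the γ-lactone is made by a (3+2) annulation of an α-branched allylsilane with chlorosulfonyl isocyanate; the ring closes by the bond from the ring oxygen O-1 to C-5, and the C–Si bond later becomes the C-4 hydroxyl.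
4. Enabling feature: in the γ-butyrolactone ring (O-1, C-2 carbonyl, C-3, C-4, C-5) the C-4 hydroxyl lies next to the O-1–C-5 bond and trans to the C-5 side chain. Read as C-4–Si, atoms C-3/C-4/C-5 are an allylsilane (C-3=C-4, Si on C-5) and O-1/C-2 an isocyanate; a 1,2-silyl shift with anti O-attack gives exactly this trans pattern.
5. The allylsilane comes from (R)-mevalonolactone (source of the quaternary carbinol) by Wittig methylenation, cross-metathesis and Cu-catalysed enantioselective allylic silylation.

Key step: step 8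

Remark (assumption): ring-A β-keto esters are written as keto or enol tautomers as convenient (the target as the enol given), and the doubly activated C-1 of 18 and 20–22 is configurationally labile and left undefined.

**Step 1**
Reactants: 1 (R)-mevalonolactone, (4R)-4-hydroxy-4-methyloxan-2-one
Product: 2 (4R)-4-methyl-4-[(triethylsilyl)oxy]oxan-2-one
Conditions: TESOTf, 2,6-lutidine, CH2Cl2, −78 → 0 °C
Reagents that add atoms: triethylsilyl trifluoromethanesulfonate, CC[Si](CC)(CC)OS(=O)(=O)C(F)(F)F
Why: Silyl ether formation at a tertiary alcohol with a silyl triflate and a hindered base is reliable; it blocks retro-aldol at the later aldehyde stages and shields the alcohol from the isocyanate of step 8, and the chiral-pool stereocentre is untouched.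

**Step 2**
Reactants: 2 (4R)-4-methyl-4-[(triethylsilyl)oxy]oxan-2-one
Product: 3 (4R)-4-methyl-4-[(triethylsilyl)oxy]oxan-2-ol (lactol, anomer mixture)
Conditions: DIBAL-H (1.1 equiv), CH2Cl2, −78 °C; Rochelle salt work-up
Reagents that add atoms: none
Why: Partial reduction of a δ-lactone with DIBAL-H should stop at the lactol because the aluminium hemiacetal is stable at −78 °C.

**Step 3**
Reactants: 3 (4R)-4-methyl-4-[(triethylsilyl)oxy]oxan-2-ol
Product: 5 (3S)-3-methyl-3-[(triethylsilyl)oxy]hex-5-en-1-ol, via hydroxy aldehyde 4 (not isolated)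
Conditions: Ph3PCH3Br, KHMDS, THF, 0 → 23 °C
Reagents that add atoms: methyltriphenylphosphonium bromide, C[P+](c1ccccc1)(c1ccccc1)c1ccccc1.[Br-] (used as its ylide, methylidenetriphenylphosphorane, C=P(c1ccccc1)(c1ccccc1)c1ccccc1)
Why: Wittig methylenation of the lactol through its ring-opened aldehyde tautomer turns the former lactone carbonyl carbon into the internal alkene carbon (the later lactone C-5); the descriptor changes from R to S only because the ranking of the two arms is reversed.

**Step 4**
Reactants: 5 (3S)-3-methyl-3-[(triethylsilyl)oxy]hex-5-en-1-ol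
Product: 7 (3S)-3-methyl-3-[(triethylsilyl)oxy]hex-5-enoic acid, via aldehyde 6 (not isolated)
Conditions: TEMPO (0.2 equiv), PhI(OAc)2 (2.2 equiv), MeCN/H2O (1:1), 23 °C
Reagents that add atoms: water, O
Why: Oxoammonium (TEMPO) oxidation of a primary alcohol through the aldehyde hydrate to the acid is selective for the CH2OH group and should leave the terminal alkene and the tertiary silyl ether alone.

**Step 5**
Reactants: 7 (3S)-3-methyl-3-[(triethylsilyl)oxy]hex-5-enoic acid
Product: 8 methyl (3S)-3-methyl-3-[(triethylsilyl)oxy]hex-5-enoate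
Conditions: MeI, K2CO3, DMF, 23 °C
Reagents that add atoms: iodomethane, CI
Why: SN2 O-methylation of the carboxylate under mild base installs the methyl ester of the target without touching the silyl ether.

**Step 6**
Reactants: 8 methyl (3S)-3-methyl-3-[(triethylsilyl)oxy]hex-5-enoate
Product: 9 methyl (3S,5E)-7-chloro-3-methyl-3-[(triethylsilyl)oxy]hept-5-enoate
Conditions: (Z)-1,4-dichlorobut-2-ene (3 equiv), second-generation Hoveyda–Grubbs catalyst (5 mol %), CH2Cl2, 40 °C
Reagents that add atoms: (Z)-1,4-dichlorobut-2-ene, ClC/C=C\CCl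
Why: Olefin cross-metathesis of a terminal alkene with an excess of a symmetric internal alkene should give the allylic chloride with the E isomer predominating; no stereocentre is formed, and a minor Z isomer would only lead to a diastereomer removable after step 8.

**Step 7**
Reactants: 9 methyl (3S,5E)-7-chloro-3-methyl-3-[(triethylsilyl)oxy]hept-5-enoate
Product: 10 methyl (3R,5S)-5-[dimethyl(phenyl)silyl]-3-methyl-3-[(triethylsilyl)oxy]hept-6-enoate
Conditions: PhMe2Si–Bpin (1.5 equiv), CuCl (5 mol %), chiral six-membered NHC·HBF4 (6 mol %), NaOMe (1.5 equiv), CH2Cl2, 0 °C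
Reagents that add atoms: dimethyl(phenyl)silylboronic acid pinacol ester, C[Si](C)(c1ccccc1)B1OC(C)(C)C(C)(C)O1
Why: Copper-catalysed enantioselective γ-selective allylic substitution (SN2′) with a silyl nucleophile released from the Si–B reagent by methoxide; the chiral NHC ligand, used as the enantiomer that gives the (5S)-silane, sets the C–Si stereocentre by catalyst control because the quaternary carbinol is too remote to interfere.

**Step 8**
Reactants: 10 methyl (3R,5S)-5-[dimethyl(phenyl)silyl]-3-methyl-3-[(triethylsilyl)oxy]hept-6-enoate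
Product: 13 methyl (3S)-4-[(2R,3S)-3-[dimethyl(phenyl)silyl]-5-oxooxolan-2-yl]-3-hydroxy-3-methylbutanoate, via N-chlorosulfonyl iminolactone 11 (not isolated), via triethylsilyl-protected lactone 12 (not isolated)
Conditions: ClSO2NCO (1.2 equiv), toluene, −78 → −20 °C; then 1 M HCl/THF (1:1), 23 °C
Reagents that add atoms: chlorosulfonyl isocyanate, O=C=NS(=O)(=O)Cl; water, O
Why: The isocyanate carbon adds to the terminal alkene carbon of 10 anti to the C–Si bond, silicon bridges the resulting β-silyl cation and shifts to the neighbouring carbon, and the amidate oxygen opens the siliranium ion at the former C–Si carbon from the face opposite to silicon, so the five-membered ring is closed by the new O–C bond; aqueous acid then hydrolyses the N-chlorosulfonyl imidate 11 to the lactone and removes the TES group. The closest known reaction type is the (3+2) annulation of allylsilanes with chlorosulfonyl isocyanate, which gives 4-silyl γ-lactams and, by O-closure and hydrolysis, 4-silyl γ-lactones. The γ-lactone ring closes in a 5-exo-tet mode, the breaking C–Si bond of the siliranium ion lying outside the new ring. Lactone C-5 is formed with inversion at the C–Si stereocentre of 10 (5S silane gives 5R lactone), and C-4 receives silicon on the alkene face it already occupies in the conformer whose allylic hydrogen eclipses the vinyl group, so silicon ends trans to the C-5 side chain. The step needs annulation to win over desilylative acylation and [2+2] closure to a β-lactam, O-closure to win over N-closure, and the hydrogen-eclipsed conformer to win over the one with the side chain eclipsed. The branched carbinyl carbon carries positive charge well and so favours opening there, the bulky neopentyl-type side chain disfavours the eclipsed conformer, low temperature in toluene with prompt acidic hydrolysis traps the kinetically formed imidate, and 10 has no other alkene or free hydroxyl for the isocyanate to attack.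

**Step 9**
Reactants: 13 methyl (3S)-4-[(2R,3S)-3-[dimethyl(phenyl)silyl]-5-oxooxolan-2-yl]-3-hydroxy-3-methylbutanoate
Product: 14 methyl (3S)-3-hydroxy-4-[(2R,3S)-3-hydroxy-5-oxooxolan-2-yl]-3-methylbutanoate
Conditions: KBr, AcOOH, NaOAc, AcOH, 23 °C
Reagents that add atoms: peracetic acid, CC(=O)OO
Why: Fleming–Tamao oxidation (ipso-bromodesilylation of the phenyl group, then peroxide attack at silicon and 1,2-shift of carbon from Si to O) converts C–Si into C–OH with retention, so the hydroxyl ends trans to the C-5 side chain; no alkene is present at this stage.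

**Step 10**
Reactants: 14 methyl (3S)-3-hydroxy-4-[(2R,3S)-3-hydroxy-5-oxooxolan-2-yl]-3-methylbutanoate
Product: 15 methyl (3S)-4-[(2R,3S)-3-[(tert-butyldimethylsilyl)oxy]-5-oxooxolan-2-yl]-3-hydroxy-3-methylbutanoate
Conditions: TBSCl (1.2 equiv), imidazole, DMF, 23 °C
Reagents that add atoms: tert-butyldimethylsilyl chloride, CC(C)(C)[Si](C)(C)Cl
Why: Silylation with TBSCl/imidazole should take the secondary hydroxyl and leave the hindered tertiary one free, which is the differentiation needed for the ring closure of step 16.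

**Step 11**
Reactants: 16 cyclohex-2-en-1-one
Product: 17 (3S)-3-(prop-1-en-2-yl)cyclohexan-1-one
Conditions: isopropenyl–Bpin (2 equiv), [Rh(cod)Cl]2 (1.5 mol %), (S)-BINAP (3.3 mol %), KOH (0.5 equiv), dioxane/H2O (10:1), 60 °C
Reagents that add atoms: isopropenylboronic acid pinacol ester, C=C(C)B1OC(C)(C)C(C)(C)O1
Why: Rhodium-catalysed asymmetric 1,4-addition of an alkenylboron reagent (Hayashi–Miyaura reaction); the Rh/(S)-BINAP alkenyl complex adds to one enantioface of the enone and should give the (S)-ketone in the same sense as other alkenyl- and arylboron reagents.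

**Step 12**
Reactants: 17 (3S)-3-(prop-1-en-2-yl)cyclohexan-1-one
Product: 18 methyl (4S)-2-oxo-4-(prop-1-en-2-yl)cyclohexane-1-carboxylate
Conditions: NaH (2.2 equiv), (MeO)2CO (3 equiv), THF, reflux; aq. HCl work-up
Reagents that add atoms: dimethyl carbonate, COC(=O)OC
Why: Claisen-type C-acylation of the ketone under equilibrating conditions ends as the enolate of the less hindered β-keto ester, acylated at C-6 away from the C-3 substituent; the existing stereocentre is not enolisable.

**Step 13**
Reactants: 18 methyl (4S)-2-oxo-4-(prop-1-en-2-yl)cyclohexane-1-carboxylate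
Product: 20 tert-butyl (4S)-2-oxo-4-(prop-1-en-2-yl)cyclohexane-1-carboxylate, via acylketene 19 (not isolated)
Conditions: t-BuOH (10 equiv), DMAP (0.3 equiv), toluene, reflux, 5 Å molecular sieves
Reagents that add atoms: tert-butanol, CC(C)(C)O
Why: DMAP-assisted ester exchange of a β-keto ester, which runs through the acylketene and is driven by trapping of methanol, installs the tert-butyl ester that releases an acylketene under mild heating in step 16.

**Step 14**
Reactants: 20 tert-butyl (4S)-2-oxo-4-(prop-1-en-2-yl)cyclohexane-1-carboxylate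
Product: 23 tert-butyl (4S)-6-oxo-4-(prop-1-en-2-yl)cyclohex-1-ene-1-carboxylate, via selenide 21 (not isolated), via selenoxide 22 (not isolated)
Conditions: NaH, THF, 0 °C; PhSeCl (1.0 equiv), −78 °C; then H2O2 (30 %), CH2Cl2, 0 °C
Reagents that add atoms: none
Why: α-Selenenylation of the preformed sodium enolate (faster than addition of PhSeCl to the isopropenyl group) followed by selenoxide syn-elimination, which can only run towards C-6, should give the doubly activated enone, to be used at once.

**Step 15**
Reactants: 15 methyl (3S)-4-[(2R,3S)-3-[(tert-butyldimethylsilyl)oxy]-5-oxooxolan-2-yl]-3-hydroxy-3-methylbutanoate; 23 tert-butyl (4S)-6-oxo-4-(prop-1-en-2-yl)cyclohex-1-ene-1-carboxylate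
Product: 24 tert-butyl (4S,6R)-6-[(3S,4S,5R)-4-[(tert-butyldimethylsilyl)oxy]-5-[(2S)-2-hydroxy-4-methoxy-2-methyl-4-oxobutyl]-2-oxooxolan-3-yl]-2-hydroxy-4-(prop-1-en-2-yl)cyclohex-1-ene-1-carboxylate
Conditions: LiHMDS (2.1 equiv), THF, −78 °C; then 23 (1.2 equiv), −78 °C; AcOH quench
Reagents that add atoms: none
Why: Michael addition of the lactone lithium enolate (the tertiary alkoxide forms first and stays a spectator) to the doubly activated enone: lactone C-3 is set by attack anti to the neighbouring silyloxy group and the ring-A centre by axial attack anti to the isopropenyl group (trans-3,5), so each ring controls its own new centre and their mutual relation follows.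

**Step 16**
Reactants: 24 tert-butyl (4S,6R)-6-[(3S,4S,5R)-4-[(tert-butyldimethylsilyl)oxy]-5-[(2S)-2-hydroxy-4-methoxy-2-methyl-4-oxobutyl]-2-oxooxolan-3-yl]-2-hydroxy-4-(prop-1-en-2-yl)cyclohex-1-ene-1-carboxylate
Product: 26 O-TBS ether of the target (nine-membered β-keto lactone closed), via acylketene 25 (not isolated)
Conditions: toluene (0.5 mM, slow addition), 110 °C, N2 sweep
Reagents that add atoms: none
Why: Thermal retro-ene loss of tert-butanol from the enolised tert-butyl β-keto ester gives an acylketene that is captured by the tertiary alcohol (acylketene macrolactonisation); the two arms are held cis on the γ-lactone and the only other hydroxyl is silylated, and no stereocentre is formed.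

**Step 17**
Reactants: 26 O-TBS ether of the target
Product: 27 CNP0302642.1 (target)
Conditions: HF·pyridine, THF/pyridine, 0 → 23 °C
Reagents that add atoms: none
Why: Fluoride-driven cleavage of the silyl ether under mildly acidic conditions avoids base, which could trigger β-elimination of the tertiary acyloxy ester or of the β-hydroxy lactone; no stereocentre is touched.

**Compound list**
1 | (R)-mevalonolactone, (4R)-4-hydroxy-4-methyloxan-2-one | O1CC[C@@](C)(O)CC1=O | starting material
2 | (4R)-4-methyl-4-[(triethylsilyl)oxy]oxan-2-one | O1CC[C@@](C)(O[Si](CC)(CC)CC)CC1=O | intermediate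
3 | (4R)-4-methyl-4-[(triethylsilyl)oxy]oxan-2-ol (lactol, anomer mixture) | O1CC[C@@](C)(O[Si](CC)(CC)CC)CC1O | intermediate
4 | (3R)-5-hydroxy-3-methyl-3-[(triethylsilyl)oxy]pentanal (open-chain tautomer of 3, not isolated) | OCC[C@@](C)(O[Si](CC)(CC)CC)CC=O | intermediate
5 | (3S)-3-methyl-3-[(triethylsilyl)oxy]hex-5-en-1-ol | OCC[C@@](C)(O[Si](CC)(CC)CC)CC=C | intermediate
6 | (3S)-3-methyl-3-[(triethylsilyl)oxy]hex-5-enal (not isolated) | O=CC[C@@](C)(O[Si](CC)(CC)CC)CC=C | intermediate
7 | (3S)-3-methyl-3-[(triethylsilyl)oxy]hex-5-enoic acid | OC(=O)C[C@@](C)(O[Si](CC)(CC)CC)CC=C | intermediate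
8 | methyl (3S)-3-methyl-3-[(triethylsilyl)oxy]hex-5-enoate | COC(=O)C[C@@](C)(O[Si](CC)(CC)CC)CC=C | intermediate
9 | methyl (3S,5E)-7-chloro-3-methyl-3-[(triethylsilyl)oxy]hept-5-enoate | COC(=O)C[C@@](C)(O[Si](CC)(CC)CC)C/C=C/CCl | intermediate
10 | methyl (3R,5S)-5-[dimethyl(phenyl)silyl]-3-methyl-3-[(triethylsilyl)oxy]hept-6-enoate | COC(=O)C[C@@](C)(O[Si](CC)(CC)CC)C[C@H]([Si](C)(C)c1ccccc1)C=C | intermediate
11 | methyl (3S)-4-[(2R,3S)-5-[(chlorosulfonyl)imino]-3-[dimethyl(phenyl)silyl]oxolan-2-yl]-3-methyl-3-[(triethylsilyl)oxy]butanoate (not isolated) | COC(=O)C[C@@](C)(O[Si](CC)(CC)CC)C[C@H]1OC(=NS(=O)(=O)Cl)C[C@@H]1[Si](C)(C)c1ccccc1 | intermediate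
12 | methyl (3S)-4-[(2R,3S)-3-[dimethyl(phenyl)silyl]-5-oxooxolan-2-yl]-3-methyl-3-[(triethylsilyl)oxy]butanoate (not isolated) | COC(=O)C[C@@](C)(O[Si](CC)(CC)CC)C[C@H]1OC(=O)C[C@@H]1[Si](C)(C)c1ccccc1 | intermediate
13 | methyl (3S)-4-[(2R,3S)-3-[dimethyl(phenyl)silyl]-5-oxooxolan-2-yl]-3-hydroxy-3-methylbutanoate | COC(=O)C[C@@](C)(O)C[C@H]1OC(=O)C[C@@H]1[Si](C)(C)c1ccccc1 | intermediate
14 | methyl (3S)-3-hydroxy-4-[(2R,3S)-3-hydroxy-5-oxooxolan-2-yl]-3-methylbutanoate | COC(=O)C[C@@](C)(O)C[C@H]1OC(=O)C[C@@H]1O | intermediate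
15 | methyl (3S)-4-[(2R,3S)-3-[(tert-butyldimethylsilyl)oxy]-5-oxooxolan-2-yl]-3-hydroxy-3-methylbutanoate | COC(=O)C[C@@](C)(O)C[C@H]1OC(=O)C[C@@H]1O[Si](C)(C)C(C)(C)C | intermediate
16 | cyclohex-2-en-1-one | O=C1C=CCCC1 | starting material
17 | (3S)-3-(prop-1-en-2-yl)cyclohexan-1-one | C=C(C)[C@@H]1CC(=O)CCC1 | intermediate
18 | methyl (4S)-2-oxo-4-(prop-1-en-2-yl)cyclohexane-1-carboxylate | C=C(C)[C@@H]1CC(=O)C(C(=O)OC)CC1 | intermediate
19 | (5S)-2-(oxomethylidene)-5-(prop-1-en-2-yl)cyclohexan-1-one (acylketene, not isolated) | C=C(C)[C@@H]1CC(=O)C(=C=O)CC1 | intermediate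
20 | tert-butyl (4S)-2-oxo-4-(prop-1-en-2-yl)cyclohexane-1-carboxylate | C=C(C)[C@@H]1CC(=O)C(C(=O)OC(C)(C)C)CC1 | intermediate
21 | tert-butyl (4S)-2-oxo-1-(phenylselanyl)-4-(prop-1-en-2-yl)cyclohexane-1-carboxylate (not isolated) | C=C(C)[C@@H]1CC(=O)C(C(=O)OC(C)(C)C)([Se]c2ccccc2)CC1 | intermediate
22 | tert-butyl (4S)-2-oxo-1-(phenylseleninyl)-4-(prop-1-en-2-yl)cyclohexane-1-carboxylate (not isolated) | C=C(C)[C@@H]1CC(=O)C(C(=O)OC(C)(C)C)([Se](=O)c2ccccc2)CC1 | intermediate
23 | tert-butyl (4S)-6-oxo-4-(prop-1-en-2-yl)cyclohex-1-ene-1-carboxylate | C=C(C)[C@@H]1CC(=O)C(C(=O)OC(C)(C)C)=CC1 | intermediate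
24 | tert-butyl (4S,6R)-6-[(3S,4S,5R)-4-[(tert-butyldimethylsilyl)oxy]-5-[(2S)-2-hydroxy-4-methoxy-2-methyl-4-oxobutyl]-2-oxooxolan-3-yl]-2-hydroxy-4-(prop-1-en-2-yl)cyclohex-1-ene-1-carboxylate | C=C(C)[C@@H]1CC(O)=C(C(=O)OC(C)(C)C)[C@H](C1)[C@@H]1C(=O)O[C@H](C[C@](C)(O)CC(=O)OC)[C@H]1O[Si](C)(C)C(C)(C)C | intermediate
25 | acylketene from 24 by loss of tert-butanol (not isolated) | C=C(C)[C@@H]1CC(=O)C(=C=O)[C@H](C1)[C@@H]1C(=O)O[C@H](C[C@](C)(O)CC(=O)OC)[C@H]1O[Si](C)(C)C(C)(C)C | intermediate
26 | O-tert-butyldimethylsilyl ether of the target | C=C(C)[C@@H]1CC(O)=C2C(=O)O[C@](C)(CC(=O)OC)C[C@H]3OC(=O)[C@H]([C@@H]3O[Si](C)(C)C(C)(C)C)[C@H]2C1 | intermediate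
27 | CNP0302642.1 | C=C(C)[C@@H]1CC(O)=C2C(=O)O[C@](C)(CC(=O)OC)C[C@H]3OC(=O)[C@H]([C@@H]3O)[C@H]2C1 | target

**Step count and risks**
Total step count: 17. Longest linear sequence: 13 steps (steps 1–10, then 15–17); steps 11–14 form the four-step ring-A branch.

Steps most likely to fail:

1. Step 8. The amidate may close through nitrogen to a γ-lactam instead of through oxygen, silicon may be lost before ring closure (desilylative acylation), a [2+2] closure may compete, or the side-chain-eclipsed conformer may react and give the cis isomer. The fallback makes the same O–C bond by epoxide opening and sets out from 8. Cross-metathesis with but-3-enoic acid should give (3E,6S)-8-methoxy-6-methyl-8-oxo-6-[(triethylsilyl)oxy]oct-3-enoic acid F1. Shi epoxidation, with the ketone enantiomer that delivers the (2S,3S)-oxirane, should give 2-[(2S,3S)-3-{(2S)-4-methoxy-2-methyl-4-oxo-2-[(triethylsilyl)oxy]butyl}oxiran-2-yl]acetic acid F2. Camphorsulfonic acid in CH2Cl2 should let the carboxyl oxygen open the epoxide at the distal carbon with inversion, giving methyl (3S)-4-[(2R,3S)-3-hydroxy-5-oxooxolan-2-yl]-3-methyl-3-[(triethylsilyl)oxy]butanoate F3. Mild acid (PPTS, MeOH) then removes the TES group, and the route is rejoined at 14.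

2. Step 16. The acylketene may oligomerise or be intercepted by traces of water (then decarboxylate) faster than the strained nine-membered ring closes. The fallback closes the ring by a C–C bond instead and sets out from 15 and 20. Heating the two together in concentrated toluene at 110 °C should give, by intermolecular acylketene capture, (2S)-1-[(2R,3S)-3-[(tert-butyldimethylsilyl)oxy]-5-oxooxolan-2-yl]-4-methoxy-2-methyl-4-oxobutan-2-yl (4S)-2-oxo-4-(prop-1-en-2-yl)cyclohexane-1-carboxylate F4. Selenenylation of its sodium enolate and selenoxide elimination should give the corresponding (4S)-6-oxo-4-(prop-1-en-2-yl)cyclohex-1-ene-1-carboxylate F5. LiHMDS at −78 °C under high dilution should then close the ring by intramolecular Michael addition of the lactone enolate, coming back to the route at 26.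

3. Step 15. The side-chain methyl ester may be enolised in competition with the lactone, the lactone enolate may expel the β-silyloxy group, the tertiary alkoxide may add to the enone, or the enone may polymerise. The fallback uses an enolate without a leaving group and sets out from 14. LDA (3.1 equiv) should form the bis-alkoxide enolate, whose Michael addition to 23 should give tert-butyl (4S,6R)-2-hydroxy-6-[(3S,4S,5R)-4-hydroxy-5-[(2S)-2-hydroxy-4-methoxy-2-methyl-4-oxobutyl]-2-oxooxolan-3-yl]-4-(prop-1-en-2-yl)cyclohex-1-ene-1-carboxylate F6. Selective silylation of its secondary hydroxyl (TBSCl, imidazole) comes back to the route at 24.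

**Further compounds**
F1 | step 8 | (3E,6S)-8-methoxy-6-methyl-8-oxo-6-[(triethylsilyl)oxy]oct-3-enoic acid | COC(=O)C[C@@](C)(O[Si](CC)(CC)CC)C/C=C/CC(=O)O
F2 | step 8 | 2-[(2S,3S)-3-{(2S)-4-methoxy-2-methyl-4-oxo-2-[(triethylsilyl)oxy]butyl}oxiran-2-yl]acetic acid | COC(=O)C[C@@](C)(O[Si](CC)(CC)CC)C[C@@H]1O[C@H]1CC(=O)O
F3 | step 8 | methyl (3S)-4-[(2R,3S)-3-hydroxy-5-oxooxolan-2-yl]-3-methyl-3-[(triethylsilyl)oxy]butanoate | COC(=O)C[C@@](C)(O[Si](CC)(CC)CC)C[C@H]1OC(=O)C[C@@H]1O
F4 | step 16 | (2S)-1-[(2R,3S)-3-[(tert-butyldimethylsilyl)oxy]-5-oxooxolan-2-yl]-4-methoxy-2-methyl-4-oxobutan-2-yl (4S)-2-oxo-4-(prop-1-en-2-yl)cyclohexane-1-carboxylate | C=C(C)[C@@H]1CC(=O)C(CC1)C(=O)O[C@](C)(CC(=O)OC)C[C@H]1OC(=O)C[C@@H]1O[Si](C)(C)C(C)(C)C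
F5 | step 16 | (2S)-1-[(2R,3S)-3-[(tert-butyldimethylsilyl)oxy]-5-oxooxolan-2-yl]-4-methoxy-2-methyl-4-oxobutan-2-yl (4S)-6-oxo-4-(prop-1-en-2-yl)cyclohex-1-ene-1-carboxylate | C=C(C)[C@@H]1CC(=O)C(=CC1)C(=O)O[C@](C)(CC(=O)OC)C[C@H]1OC(=O)C[C@@H]1O[Si](C)(C)C(C)(C)C
F6 | step 15 | tert-butyl (4S,6R)-2-hydroxy-6-[(3S,4S,5R)-4-hydroxy-5-[(2S)-2-hydroxy-4-methoxy-2-methyl-4-oxobutyl]-2-oxooxolan-3-yl]-4-(prop-1-en-2-yl)cyclohex-1-ene-1-carboxylate | C=C(C)[C@@H]1CC(O)=C(C(=O)OC(C)(C)C)[C@H](C1)[C@@H]1C(=O)O[C@H](C[C@](C)(O)CC(=O)OC)[C@H]1O
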